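**Retrosynthetic overview**

- Feature: in the pyrrole ring, C2 carries N1 and Br and C3 carries Cl. C2 is therefore an isocyanide dibromide carbon that has given up one bromide, and C3 is a benzylic chloride carbon.
- Disconnection 1 (C2–C3, the only ring formed): the indole is opened to N-[3,6-dibromo-2-(chloromethyl)phenyl]carbonimidic dibromide. The benzylic carbanion closes onto N=CBr2; the dibromobenzene ring is carried intact.
- Disconnection 2: dibromide ⇒ isocyanide (Br2 addition) ⇒ formamide (dehydration) ⇒ (2-amino-3,6-dibromophenyl)methanol (N-formylation, OH to Cl).
- Disconnection 3: amino alcohol ⇒ 3,6-dibromo-2-fluorobenzaldehyde (azide SNAr, reductions) ⇒ 1,4-dibromo-2-fluorobenzene + DMF (ortho-lithiation/formylation).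

Key step: step 8

Remark: the target has no stereocentre and is achiral, so no enantiocontrol is needed and none is planned.

**Route**

Step 1
Reactants: 1 1,4-dibromo-2-fluorobenzene
Product: 3 3,6-dibromo-2-fluorobenzaldehyde, via (3,6-dibromo-2-fluorophenyl)lithium 2 (not isolated)
Conditions: LDA (1.1 equiv, commercial solution), THF, −78 °C; DMF, −78 → −20 °C; aq. HCl
Reagents that add atoms: N,N-dimethylformamide, CN(C)C=O; lithium diisopropylamide, [Li]N(C(C)C)C(C)C (lithium of 2 only)
Why: Directed ortho-lithiation followed by formylation with DMF: the ring proton between fluorine and bromine is the most acidic, and at −78 °C LDA should remove it without halogen migration or aryne formation.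

Step 2
Reactants: 3 3,6-dibromo-2-fluorobenzaldehyde
Product: 4 2-azido-3,6-dibromobenzaldehyde
Conditions: NaN3 (1.3 equiv), DMSO, 45 °C, dark
Reagents that add atoms: sodium azide, [Na+].[N-]=[N+]=[N-]
Why: Nucleophilic aromatic substitution: fluoride ortho to the formyl group is by far the best leaving group on the ring, so azide should replace it in preference to the ortho bromine, as in the usual conversion of 2-fluorobenzaldehydes into 2-azidobenzaldehydes.

Step 3
Reactants: 4 2-azido-3,6-dibromobenzaldehyde
Product: 6 (2-amino-3,6-dibromophenyl)methanol, via (2-azido-3,6-dibromophenyl)methanol 5 (not isolated)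
Conditions: NaBH4, THF/MeOH, 0 °C; then Zn dust, NH4Cl, H2O, rt
Reagents that add atoms: none
Why: Borohydride reduction of the aldehyde followed by zinc/ammonium chloride reduction of the aryl azide; neither reagent attacks aryl bromides, and reducing the aldehyde first keeps the new amine from condensing with a formyl group.

Step 4
Reactants: 6 (2-amino-3,6-dibromophenyl)methanol
Product: 8 N-[3,6-dibromo-2-(hydroxymethyl)phenyl]formamide, via 3,6-dibromo-2-formamidobenzyl formate 7 (not isolated)
Conditions: HCO2H/Ac2O (acetic formic anhydride, 3 equiv), THF, 0 °C → rt; then K2CO3 (cat.), MeOH, 0 °C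
Reagents that add atoms: acetic formic anhydride, CC(=O)OC=O, made from formic acid, OC=O, and acetic anhydride, CC(=O)OC(C)=O
Why: N-Formylation with a mixed anhydride reactive enough for a hindered, electron-poor aniline; the benzylic formate formed alongside is far more labile than the formanilide and should be removed selectively by brief carbonate-catalysed transesterification.

Step 5
Reactants: 8 N-[3,6-dibromo-2-(hydroxymethyl)phenyl]formamide
Product: 9 N-[3,6-dibromo-2-(chloromethyl)phenyl]formamide
Conditions: SOCl2 (1.2 equiv), CH2Cl2, 0 °C → rt; cold aq. NaHCO3 wash; used promptly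
Reagents that add atoms: thionyl chloride, O=S(Cl)Cl
Why: Deoxychlorination of a primary benzylic alcohol with thionyl chloride, the standard way from N-acyl-2-aminobenzyl alcohols to N-acyl-2-(chloromethyl)anilines; no DMF is added so that the formamide is not activated.

Step 6
Reactants: 9 N-[3,6-dibromo-2-(chloromethyl)phenyl]formamide
Product: 10 1,4-dibromo-2-(chloromethyl)-3-isocyanobenzene
Conditions: POCl3 (1.2 equiv), Et3N (4 equiv), CH2Cl2, −30 → 0 °C; cold aq. Na2CO3
Reagents that add atoms: none
Why: Ugi dehydration of a formanilide to the isocyanide with POCl3 and a tertiary amine; at low temperature the dehydration should be faster than base-induced loss of HCl from the benzylic chloride.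

Step 7
Reactants: 10 1,4-dibromo-2-(chloromethyl)-3-isocyanobenzene
Product: 11 N-[3,6-dibromo-2-(chloromethyl)phenyl]carbonimidic dibromide
Conditions: Br2 (1.0 equiv), CH2Cl2, −78 → 0 °C; evaporation under argon, crude product used dry
Reagents that add atoms: bromine, BrBr
Why: α-Addition of bromine to the divalent isocyanide carbon, the standard route to carbonimidic dibromides; it is fast at −78 °C, well before any ring or benzylic bromination.

Step 8
Reactants: 11 N-[3,6-dibromo-2-(chloromethyl)phenyl]carbonimidic dibromide
Product: 15 2,4,7-tribromo-3-chloro-1H-indole, via α-lithio benzylic chloride 12 (not isolated), via 2,4,7-tribromo-3-chloro-3H-indole 13 (not isolated), via lithium 2,4,7-tribromo-3-chloroindol-1-ide 14 (not isolated)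
Conditions: LiTMP (2.2 equiv, from 2,2,6,6-tetramethylpiperidine/n-BuLi), THF, −95 °C, slow addition of 11; → −78 °C; AcOH, −78 °C
Reagents that add atoms: lithium 2,2,6,6-tetramethylpiperidide, [Li]N1C(C)(C)CCCC1(C)C (lithium of 12 and 14 only; nothing in 15)
Why: Proposed new method: the first equivalent of LiTMP removes a proton from the CH2Cl group, acidified by chlorine and by the electron-poor dibromoaryl ring, and the α-chlorobenzyl carbanion 12 adds to the neighbouring N=CBr2 carbon to give an anilide-type nitrogen anion that expels one bromide, forming C2–C3 and the 3H-indole 13. The second equivalent removes the now doubly activated C3–H to give the aromatic indolide 14, which is protonated on nitrogen at the quench, so one imidoyl bromine is the leaving group and the other remains as the C2 bromine without any halogenation of an indole. The closest known reaction types are the base-induced cyclisation of ortho-alkylphenyl isocyanides to indoles, the closure of ortho benzylic anions or ylides onto amide and imidoyl carbons (Madelung type, intramolecular Wittig) and the substitution of isocyanide dihalides by carbon nucleophiles; closure of an α-halobenzyl anion onto a carbonimidic dibromide is not an established reaction. The pyrrole ring closes in a formal 5-endo-trig mode, which should be tolerated because the nucleophile is a delocalised benzylic anion (the closure can be read as a 1,5-electrocyclisation of a six-electron azapentadienyl anion) and because the dibromo-substituted imine carbon is strongly electrophilic. No stereocentre is formed. The step needs benzylic deprotonation to win over attack of the base on the imidoyl carbon or its bromine, over α-elimination of the carbenoid and over ring lithiation beside bromine; the bulk of LiTMP, the temperature near −95 °C and the five-atom proximity of the internal electrophile are relied on for this.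

**Compound list**

1 | 1,4-dibromo-2-fluorobenzene | Fc1cc(Br)ccc1Br | starting material
2 | (3,6-dibromo-2-fluorophenyl)lithium | [Li]c1c(F)c(Br)ccc1Br | intermediate (not isolated)
3 | 3,6-dibromo-2-fluorobenzaldehyde | O=Cc1c(F)c(Br)ccc1Br | intermediate
4 | 2-azido-3,6-dibromobenzaldehyde | O=Cc1c(N=[N+]=[N-])c(Br)ccc1Br | intermediate
5 | (2-azido-3,6-dibromophenyl)methanol | OCc1c(N=[N+]=[N-])c(Br)ccc1Br | intermediate (not isolated)
6 | (2-amino-3,6-dibromophenyl)methanol | Nc1c(Br)ccc(Br)c1CO | intermediate
7 | 3,6-dibromo-2-formamidobenzyl formate | O=CNc1c(Br)ccc(Br)c1COC=O | intermediate (not isolated)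
8 | N-[3,6-dibromo-2-(hydroxymethyl)phenyl]formamide | O=CNc1c(Br)ccc(Br)c1CO | intermediate
9 | N-[3,6-dibromo-2-(chloromethyl)phenyl]formamide | O=CNc1c(Br)ccc(Br)c1CCl | intermediate
10 | 1,4-dibromo-2-(chloromethyl)-3-isocyanobenzene | [C-]#[N+]c1c(Br)ccc(Br)c1CCl | intermediate
11 | N-[3,6-dibromo-2-(chloromethyl)phenyl]carbonimidic dibromide | ClCc1c(Br)ccc(Br)c1N=C(Br)Br | intermediate
12 | {chloro[3,6-dibromo-2-(dibromomethylideneamino)phenyl]methyl}lithium (α-lithio benzylic chloride) | [Li]C(Cl)c1c(Br)ccc(Br)c1N=C(Br)Br | intermediate (not isolated)
13 | 2,4,7-tribromo-3-chloro-3H-indole (racemic at C3, transient) | ClC1C(Br)=Nc2c(Br)ccc(Br)c12 | intermediate (not isolated)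
14 | lithium 2,4,7-tribromo-3-chloroindol-1-ide | [Li]n1c(Br)c(Cl)c2c(Br)ccc(Br)c12 | intermediate (not isolated)
15 | 2,4,7-tribromo-3-chloro-1H-indole | Clc1c(Br)[nH]c2c(Br)ccc(Br)c12 | target

**Step count**

Total step count: 8. Longest linear sequence: 8 steps (fully linear from 1).

**Steps most likely to fail**

1. Step 8 (proposed new method). Benzylic deprotonation may be outrun by attack of the amide base on the imidoyl carbon or its bromine (reverting to the isocyanide), by α-elimination of the carbenoid, or by ring metalation next to bromine, so that the ring does not close or closes without the C2 bromine. The fallback uses known chemistry, sets out from 9 and comes back at 15. Compound 9 is heated with PPh3 in MeCN to give {[3,6-dibromo-2-(formylamino)phenyl]methyl}triphenylphosphonium chloride F1. t-BuOK in hot toluene forms the ylide, which undergoes intramolecular Wittig reaction with the formamide carbonyl to give 4,7-dibromo-1H-indole F2. NCS in DMF at 0 °C chlorinates the most nucleophilic position C3 to give 4,7-dibromo-3-chloro-1H-indole F3. NBS in CH2Cl2 then brominates the remaining pyrrole position C2 and should deliver 15.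

2. Step 6. Under the amine base, loss of HCl from the benzylic chloride next to the acidic formanilide N–H, or closure of the activated formamide oxygen onto the benzylic carbon, may compete with dehydration. The fallback introduces chlorine only after the isocyanide is in place; it sets out from 7 (isolated instead of being methanolysed in step 4) and comes back at 10. POCl3/Et3N dehydrates 7 to (3,6-dibromo-2-isocyanophenyl)methyl formate F4. K2CO3 (cat.) in MeOH at 0 °C removes the formate to give (3,6-dibromo-2-isocyanophenyl)methanol F5. MsCl/Et3N at −20 °C gives (3,6-dibromo-2-isocyanophenyl)methyl methanesulfonate F6, and LiCl in THF displaces the mesylate to give 10.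

3. Step 5. Thionyl chloride may activate the formamide as well as the alcohol, and the neighbouring oxygen may then close a 4H-3,1-benzoxazine ring instead of leaving the open chloromethyl formamide. The fallback chlorinates before the acyl group is present; it sets out from 6 and comes back at 9. Compound 6 is treated with SOCl2 in CH2Cl2 to give 3,6-dibromo-2-(chloromethyl)anilinium chloride F7, a hindered and weakly nucleophilic aniline that is kept as its salt. F7 is formylated with acetic formic anhydride and sodium acetate in THF at 0 °C to give 9.

**Further compounds**

F1 | step 8 | {[3,6-dibromo-2-(formylamino)phenyl]methyl}triphenylphosphonium chloride | O=CNc1c(Br)ccc(Br)c1C[P+](c1ccccc1)(c1ccccc1)c1ccccc1.[Cl-]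
F2 | step 8 | 4,7-dibromo-1H-indole | Brc1ccc(Br)c2[nH]ccc12
F3 | step 8 | 4,7-dibromo-3-chloro-1H-indole | Clc1c[nH]c2c(Br)ccc(Br)c12
F4 | step 6 | (3,6-dibromo-2-isocyanophenyl)methyl formate | [C-]#[N+]c1c(Br)ccc(Br)c1COC=O
F5 | step 6 | (3,6-dibromo-2-isocyanophenyl)methanol | [C-]#[N+]c1c(Br)ccc(Br)c1CO
F6 | step 6 | (3,6-dibromo-2-isocyanophenyl)methyl methanesulfonate | [C-]#[N+]c1c(Br)ccc(Br)c1COS(C)(=O)=O
F7 | step 5 | 3,6-dibromo-2-(chloromethyl)anilinium chloride | [NH3+]c1c(Br)ccc(Br)c1CCl.[Cl-]
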